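## Structural features

The target is an achiral, twofold-symmetric dimer: two 7-acetyl-3,6,8-trihydroxy-4,4-dimethylnaphthalen-1(4H)-one units are joined C2 to C2' through a single methylene carbon. In each half, ring B is an enolised cyclic β-diketone (C1 ketone, C2, C3 enol) closed by the quaternary carbon C4 with its two methyl groups, and it is fused through C4a–C8a to the aromatic ring A. Ring A carries hydroxyls at C6 and C8 and an acetyl group at C7 between them, so O8–H sits chelated between the C1 ketone and the acetyl carbonyl, and only C5 bears hydrogen. There is no stereocentre, since C4 carries two identical methyl groups; the only isomerism is keto–enol tautomerism of the dione units. The fragile elements are the methylene bridge between two vinylogous acids (retro-Michael exchange in base, cyclodehydration to a pyran under acid or Lewis acid), the polyphenolic enolates (air oxidation in base) and the acetyl group on the electron-rich ring (loss in hot strong acid). The real difficulty is regiochemistry and the order of events: a quaternary carbon at C4 between the arene and an enol carbon, an acetyl group exactly at C7, and a C2 carbon that must stay silent until the bridge is made. The key step uses the fact that C4 of ring B is, in the aromatic naphthalene-1,3-diol form, the one free CH that is ortho to O3 and para to O1; methylating it twice installs both methyl groups and locks ring B in its dione form.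

## Logic of the disconnections

18 is cut at both C2–CH2 bonds into two molecules of 15 and the one-carbon unit 16. The symmetry halves the problem, and the bond is the one a cyclic 1,3-dione forms with an aldehyde by condensation followed by conjugate addition. The forward step demands that C2 be the only carbon nucleophile; in 15 ring A is deactivated by two acyl groups and C5 is shielded by the peri methyl groups. The bridge is made last so that it never meets a Lewis acid.

15 is traced back to 12 by restoring the C2 ester and the O6 methyl ether. The ester is deliberately kept up to this point: it blocks C2, the most nucleophilic carbon of the dione, during the acetylation. Removing it first would send the acetyl group to C2. The forward step must cleave one ether and remove the ester without touching the acetyl group.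

12 is cut at the C7–acetyl bond to 9 and 10. A Fries rearrangement needs an aryl ester, and O8 is a methyl ether straight after the key step, so 9 with a free O8–H is the required substrate. Only one acetate can then migrate, C7 is its only free ortho position, and C5 is hindered by the C4 methyl groups.

9 is traced back to 8 by re-methylating O8. The forward cleavage is selective because only O8 is peri to the C1 ketone and can form a six-membered chelate with a boron Lewis acid; O6 cannot.

8 is cut at both C4–CH3 bonds to 5 and two molecules of 6. This removes the quaternary carbon and returns ring B to a flat aromatic naphthalenediol. The forward step must alkylate carbon and not oxygen, and C4 and not C2; the C2 ester of 5 and the ring A methyl ethers secure this. The methyl ester is the right choice because it alone survives the acid of the preceding cyclisation and still serves as blocking group twice.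

5 is cut at the C1–C8a aryl–acyl bond to 4. The forward reaction is an intramolecular acylation of the arene by one malonate ester. Both ring positions ortho to the side chain are equivalent and activated by the two methoxy groups, so there is no regiochemical question.

4 is cut at the ketone–malonate bond to 2 and 3, and 2 comes from 1 by activation of the acid. The forward C-acylation needs a chelated magnesium enolate so that the more acidic product does not quench the reaction or acylate again.

## Other disconnections considered

Alternative 1: The cut goes through C4a–C8a and C7–C8 of the monomer and unravels both rings into the open-chain keto ester A1 (methyl 6-methyl-6-(6-methyl-4-oxo-4H-pyran-2-yl)-3,5-dioxoheptanoate), in which the pyranone masks a triketide. In the forward sense base would form the carbanion next to the ester, this would add to the pyranone carbon bearing the CMe2 group, the heterocycle would open to a 1,3-diketone, and the central carbon of that diketone would close ring A by Claisen condensation on the ester. The product A2 (7-acetyl-3,6,8-trihydroxy-4,4-dimethylnaphthalen-1(4H)-one) is the same compound as 15.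
- In its favour: the acetyl group and both phenols are placed by chain folding, with no Fries rearrangement, no phenol protection and no ring A regiochemistry. Two rings close in one operation and the bridging substrate is obtained directly. On ring A this plan is better than the chosen one, which spends steps 5 to 7 there.
- Against it: A1 is a 3,5-dioxo ester beside a quaternary carbon and needs several dianion-type C–C bond formations. Its chain can lactonise onto its own ester. The most acidic carbon (between the two ketones) is not the one that must attack, and the attack must occur at a pyranone carbon carrying a tertiary alkyl group.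
- Comparison: on structure the alternative is the better plan; on mechanism the chosen key step is safer, because it has a single reactive carbon where the cascade has several branch points; on step count the two are about equal once the preparation of A1 is included.

Alternative 2: The cut is at both C4a–C5 bonds of the des-acetyl dimer and leads to the methylene-bridged bis(acetoacetyl) triketone A3 (4,4'-methylenebis[3,5-dihydroxy-6,6-dimethyl-2-(3-oxobutanoyl)cyclohexa-2,4-dien-1-one]). In the forward sense the terminal methyl of each side chain would condense with the neighbouring ring carbonyl and dehydrate, closing both aromatic rings to A4 (2,2'-methylenebis(3,6,8-trihydroxy-4,4-dimethylnaphthalen-1(4H)-one)).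
- In its favour: the gem-dimethyl groups come from the same exhaustive C-methylation chemistry as in the chosen plan (equal on this point). The route is convergent, forms two rings at once, needs no protecting groups and could reach A4 in fewer steps (better on paper).
- Against it: the terminal methyl is the least acidic carbon acid of A3. The carbonyl it must attack is part of an anionic, fully enolised triketone next to the quaternary carbon. The side chain can close on a ring enol oxygen to a pyranone instead. The bridge is exposed to the aldol conditions.
- Decisive drawback: A4 still lacks both C7 acetyl groups. They would have to be introduced twice on the dimer under Lewis acid, with C5 and the bridge exposed.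
- Comparison: the chosen plan is longer but keeps every harsh step at the monomer stage.

Alternative 3: The cut is at C1–C2 and C3–C4 of ring B and leads to the benzocyclobutenone A5 (3,5-dimethoxy-8,8-dimethylbicyclo[4.2.0]octa-1,3,5-trien-7-one) and the ynol ether A6 (ethoxyethyne). In the forward sense, thermal four-electron ring opening of A5 would give an ortho-quinoid vinylketene. Its electrophilic ketene carbon would bond to the nucleophilic terminal carbon of A6 and the CMe2 terminus to the oxygenated carbon, closing ring B as A7 (3-ethoxy-6,8-dimethoxy-4,4-dimethylnaphthalen-1(4H)-one).
- In its favour: the quaternary carbon is already in A5, so there is no carbon-versus-oxygen alkylation question, and ring B arrives with C2–H and no ester to remove. On these two points it is better than the chosen plan.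
- Against it: A5 is not a stock compound and its preparation costs several steps with its own regiochemical problem. Opening a benzocyclobutenone breaks aromaticity and needs temperatures at which A6 is volatile and prone to polymerise. A7 still needs the C7 acetyl group (with C2 unblocked), three ether cleavages and the bridge.
- Comparison: equal on what remains to be done on ring A, better at the quaternary centre, worse in access to the precursor and in step count; the chosen precursor is three steps from stock materials.

Key step: step 4

Remark: each 3-hydroxy-1-oxo unit is written as one enol tautomer; the tautomers interconvert and count as one compound, and no compound in the route has a stereocentre.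

## Route

Step 1
Reactants: 1 3,5-dimethoxyphenylacetic acid
Product: 2 3,5-dimethoxyphenylacetyl chloride
Conditions: (COCl)2 (1.2 equiv), DMF (cat.), CH2Cl2, 0 °C → rt; evaporate, use crude
Reagents that add atoms: oxalyl chloride, ClC(=O)C(=O)Cl
Why: Standard acid chloride formation through the catalytic chloroiminium species; the aryl methyl ethers are inert and the volatile co-products leave on evaporation.

Step 2
Reactants: 2 3,5-dimethoxyphenylacetyl chloride; 3 dimethyl malonate
Product: 4 dimethyl 2-[2-(3,5-dimethoxyphenyl)acetyl]propanedioate
Conditions: MgCl2 (1.1 equiv), Et3N (2.2 equiv), MeCN, 0 °C → rt; 1 M HCl work-up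
Reagents that add atoms: dimethyl malonate (3), COC(=O)CC(=O)OC
Why: C-acylation of the chelated magnesium enolate of a malonate (soft enolisation); magnesium holds the more acidic acylmalonate as a chelate, which prevents O-acylation and double acylation, and any arylketene formed from 2 and the amine is captured at the same carbon.

Step 3
Reactants: 4 dimethyl 2-[2-(3,5-dimethoxyphenyl)acetyl]propanedioate
Product: 5 methyl 1,3-dihydroxy-6,8-dimethoxynaphthalene-2-carboxylate
Conditions: MeSO3H (neat), 25 °C; pour onto ice
Reagents that add atoms: none
Why: Intramolecular Friedel–Crafts acylation of the arene by one malonate ester carbonyl, followed by enolisation to the aromatic diol (the arylacetylmalonate to 1,3-dihydroxy-2-naphthoate cyclisation); the position attacked is ortho to the side chain and ortho/para to the two methoxy groups, both such positions are equivalent, and a non-sulfonating acid is chosen for the electron-rich ring.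

Step 4
Reactants: 5 methyl 1,3-dihydroxy-6,8-dimethoxynaphthalene-2-carboxylate; 6 iodomethane
Product: 8 methyl 3-hydroxy-6,8-dimethoxy-4,4-dimethyl-1-oxo-1,4-dihydronaphthalene-2-carboxylate, via 4-monomethyl naphthalenediol ester 7 (not isolated)
Conditions: NaOMe (3.5 equiv), MeI (3 equiv), degassed MeOH, Ar, 0 °C → 45 °C; then 1 M HCl
Reagents that add atoms: iodomethane (6), CI
Why: NaOMe in methanol deprotonates 5 twice to the naphthalene-1,3-diolate, which is also the dienolate of a cyclic β-keto ester, so its γ-carbon C4 (ortho to O3, para to O1) has the highest carbanion character. SN2 attack of C4 on iodomethane gives a 4-methyl dione that tautomerises back to the aromatic diol 7; a second deprotonation and a second SN2 attack at the same carbon forms the other C4–CH3 bond, and 8, with no hydrogen left on C4, stays dearomatised. The closest known reaction types are the exhaustive C-methylation of acylphloroglucinols to filicinic and syncarpic acid derivatives with NaOMe and iodomethane, and the dearomative C4-alkylation of 2-substituted naphthalene-1,3-diols. No ring is closed and no stereocentre is formed, because the new quaternary carbon carries two identical methyl groups. The selectivity needed is C4 over C2, over oxygen and over ring A: C2 is fully substituted and its charge is drawn into the ester, methanol hydrogen-bonds the oxygen termini of the ambident anion so that the soft electrophile is taken at carbon, and the ring A oxygens are methyl ethers and not phenoxides. Under the conditions the product exists as a stabilised, weakly nucleophilic β-tricarbonyl anion, which should protect it from a third methylation while iodomethane is kept near three equivalents. Air is excluded because the electron-rich dianion would otherwise be oxidised at C4.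

Step 5
Reactants: 8 methyl 3-hydroxy-6,8-dimethoxy-4,4-dimethyl-1-oxo-1,4-dihydronaphthalene-2-carboxylate
Product: 9 methyl 3,8-dihydroxy-6-methoxy-4,4-dimethyl-1-oxo-1,4-dihydronaphthalene-2-carboxylate
Conditions: BCl3 (2.5 equiv), CH2Cl2, −78 °C → 0 °C; H2O quench
Reagents that add atoms: none
Why: Chelation-controlled ether cleavage: only the O8 methyl ether is peri to the C1 ketone and can form the six-membered boron chelate that delivers chloride to its methyl group; the O6 ether and, at this temperature, the methyl ester should remain.

Step 6
Reactants: 9 methyl 3,8-dihydroxy-6-methoxy-4,4-dimethyl-1-oxo-1,4-dihydronaphthalene-2-carboxylate; 10 acetic anhydride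
Product: 12 methyl 7-acetyl-3,8-dihydroxy-6-methoxy-4,4-dimethyl-1-oxo-1,4-dihydronaphthalene-2-carboxylate, via C8 acetate 11 (not isolated)
Conditions: Ac2O (4 equiv), BF3·OEt2 (4 equiv), 1,2-dichloroethane, 80 °C; then MeOH–H2O, 60 °C
Reagents that add atoms: acetic anhydride (10), CC(=O)OC(C)=O
Why: O-acetylation of the phenol followed by BF3-promoted ortho-Fries rearrangement; C7 is the only free position ortho to O8 and is also activated by the O6 ether, the para position C5 is shielded by the peri C4 methyl groups, C2 is blocked by the ester, and the methanolic work-up cleaves boron chelates and any enol acetate.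

Step 7
Reactants: 12 methyl 7-acetyl-3,8-dihydroxy-6-methoxy-4,4-dimethyl-1-oxo-1,4-dihydronaphthalene-2-carboxylate
Product: 15 7-acetyl-3,6,8-trihydroxy-4,4-dimethylnaphthalen-1(4H)-one, via O6-demethylated ester 13 (not isolated), via beta-keto acid 14 (not isolated)
Conditions: BBr3 (4 equiv), CH2Cl2, −78 °C → rt; H2O quench, solvent exchange; then 2 M HCl, 1,4-dioxane, 90 °C
Reagents that add atoms: none
Why: BBr3 cleaves the O6 methyl ether, assisted by chelation to the adjacent acetyl carbonyl; heating the quenched material in aqueous acid hydrolyses the vinylogous β-keto ester, and the acid loses CO2 through the usual six-membered transition state (β-keto ester hydrolysis and decarboxylation), which frees C2 only now.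

Step 8
Reactants: 15 7-acetyl-3,6,8-trihydroxy-4,4-dimethylnaphthalen-1(4H)-one (2 equiv); 16 formaldehyde (charged as paraformaldehyde)
Product: 18 2,2'-methylenebis[7-acetyl-3,6,8-trihydroxy-4,4-dimethylnaphthalen-1(4H)-one] (CNP0295164.0), via 2-methylidene trione 17 (not isolated)
Conditions: (CH2O)n (0.5 equiv CH2O), NaOAc (0.2 equiv), EtOH–H2O 9:1, N2, 50 °C
Reagents that add atoms: formaldehyde (16), C=O
Why: Knoevenagel condensation of the cyclic 1,3-dione at C2 with formaldehyde, then Michael addition of a second dione to the resulting enone, as in the reaction of dimedone with formaldehyde; C2 is the only carbon acid, ring A is deactivated by two acyl groups with C5 hindered, and the dione is always in excess over the aldehyde.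

## Compound list

1 | 3,5-dimethoxyphenylacetic acid | OC(=O)Cc1cc(OC)cc(OC)c1 | starting material
2 | 3,5-dimethoxyphenylacetyl chloride | ClC(=O)Cc1cc(OC)cc(OC)c1 | intermediate
3 | dimethyl malonate | COC(=O)CC(=O)OC | starting material
4 | dimethyl 2-[2-(3,5-dimethoxyphenyl)acetyl]propanedioate | COC(=O)C(C(=O)OC)C(=O)Cc1cc(OC)cc(OC)c1 | intermediate
5 | methyl 1,3-dihydroxy-6,8-dimethoxynaphthalene-2-carboxylate | COC(=O)c1c(O)cc2cc(OC)cc(OC)c2c1O | intermediate
6 | iodomethane | CI | starting material
7 | methyl 1,3-dihydroxy-6,8-dimethoxy-4-methylnaphthalene-2-carboxylate | COC(=O)c1c(O)c(C)c2cc(OC)cc(OC)c2c1O | intermediate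
8 | methyl 3-hydroxy-6,8-dimethoxy-4,4-dimethyl-1-oxo-1,4-dihydronaphthalene-2-carboxylate | COC(=O)C1=C(O)C(C)(C)c2cc(OC)cc(OC)c2C1=O | intermediate
9 | methyl 3,8-dihydroxy-6-methoxy-4,4-dimethyl-1-oxo-1,4-dihydronaphthalene-2-carboxylate | COC(=O)C1=C(O)C(C)(C)c2cc(OC)cc(O)c2C1=O | intermediate
10 | acetic anhydride | CC(=O)OC(C)=O | starting material
11 | methyl 8-acetoxy-3-hydroxy-6-methoxy-4,4-dimethyl-1-oxo-1,4-dihydronaphthalene-2-carboxylate | COC(=O)C1=C(O)C(C)(C)c2cc(OC)cc(OC(C)=O)c2C1=O | intermediate
12 | methyl 7-acetyl-3,8-dihydroxy-6-methoxy-4,4-dimethyl-1-oxo-1,4-dihydronaphthalene-2-carboxylate | COC(=O)C1=C(O)C(C)(C)c2cc(OC)c(C(C)=O)c(O)c2C1=O | intermediate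
13 | methyl 7-acetyl-3,6,8-trihydroxy-4,4-dimethyl-1-oxo-1,4-dihydronaphthalene-2-carboxylate | COC(=O)C1=C(O)C(C)(C)c2cc(O)c(C(C)=O)c(O)c2C1=O | intermediate
14 | 7-acetyl-3,6,8-trihydroxy-4,4-dimethyl-1-oxo-1,4-dihydronaphthalene-2-carboxylic acid | OC(=O)C1=C(O)C(C)(C)c2cc(O)c(C(C)=O)c(O)c2C1=O | intermediate
15 | 7-acetyl-3,6,8-trihydroxy-4,4-dimethylnaphthalen-1(4H)-one | CC(=O)c1c(O)cc2c(c1O)C(=O)C=C(O)C2(C)C | intermediate
16 | formaldehyde (charged as paraformaldehyde) | C=O | starting material
17 | 7-acetyl-6,8-dihydroxy-4,4-dimethyl-2-methylidenenaphthalene-1,3(2H,4H)-dione | CC(=O)c1c(O)cc2c(c1O)C(=O)C(=C)C(=O)C2(C)C | intermediate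
18 | 2,2'-methylenebis[7-acetyl-3,6,8-trihydroxy-4,4-dimethylnaphthalen-1(4H)-one] | CC(=O)c1c(O)cc2c(c1O)C(=O)C(CC1=C(O)C(C)(C)c3cc(O)c(C(C)=O)c(O)c3C1=O)=C(O)C2(C)C | target

## Step count and least certain steps

Total step count: 8. Longest linear sequence: 8 steps (1 to 18); 3, 6, 10 and 16 are bought.

Step 4 (key step). The most likely failure is alkylation at oxygen in competition with carbon, which would give naphthyl methyl ethers that can no longer be dearomatised. Other risks are stalling after the first methyl group, because the second alkylation builds a quaternary benzylic carbon, a third methylation at C2 or O3 if iodomethane is in large excess, and oxidative degradation of the dianion if air enters. The fallback makes the quaternary carbon before ring B exists and sets out from 1. Fischer esterification (MeOH, H2SO4) should give methyl 2-(3,5-dimethoxyphenyl)acetate F1. Exhaustive α-methylation (NaH, MeI, THF–DMF) should give methyl 2-(3,5-dimethoxyphenyl)-2-methylpropanoate F2. Saponification (LiOH, aqueous MeOH, reflux) should give 2-(3,5-dimethoxyphenyl)-2-methylpropanoic acid F3, and (COCl)2 with DMF should give 2-(3,5-dimethoxyphenyl)-2-methylpropanoyl chloride F4. Acylation of 3 under the conditions of step 2 should give dimethyl 2-[2-(3,5-dimethoxyphenyl)-2-methylpropanoyl]propanedioate F5. Cyclisation of F5 in MeSO3H, helped by the gem-dialkyl effect, comes back to the route at 8.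

Step 6. The most likely failure is that the acetyl group stays on oxygen or migrates too slowly, because ring A is deactivated by the C1 ketone and its phenol is tied up as a boron chelate; migration to C5 is the lesser concern. The fallback replaces electrophilic acylation by halogenation and cross-coupling and sets out from 9. Bromination ortho to the phenol (NBS, i-Pr2NH cat., CH2Cl2, 0 °C) should give methyl 7-bromo-3,8-dihydroxy-6-methoxy-4,4-dimethyl-1-oxo-1,4-dihydronaphthalene-2-carboxylate F6. Stille coupling with tributyl(1-ethoxyvinyl)stannane and the zerovalent palladium catalyst Pd(PPh3)4 (toluene, 100 °C) should give methyl 7-(1-ethoxyethenyl)-3,8-dihydroxy-6-methoxy-4,4-dimethyl-1-oxo-1,4-dihydronaphthalene-2-carboxylate F7. Hydrolysis of the enol ether (1 M HCl, THF) comes back at 12.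

Step 7. The most likely failure is incomplete hydrolysis of the chelated, hindered vinylogous ester in the acid stage, or slow loss of the C7 acetyl group on prolonged heating in acid. The fallback removes the ester by nucleophilic dealkylation instead of acyl hydrolysis and sets out from 12. Krapcho dealkoxycarbonylation (LiCl, wet DMSO, 130 °C) should give 7-acetyl-3,8-dihydroxy-6-methoxy-4,4-dimethylnaphthalen-1(4H)-one F8. Ether cleavage (BBr3, CH2Cl2, −78 °C → 0 °C) comes back at 15.

Step 8. The most likely failure is over-condensation: hydroxymethylation at a second site, self-reaction of the transient enone when formaldehyde is locally in excess, or cyclodehydration of the bis(dione) to a pyran on heating. The fallback forms the two C–C bonds one at a time and sets out from 15. One portion of 15 is treated with dimethylmethyleneiminium iodide (MeCN, rt) to give the Mannich base 7-acetyl-2-[(dimethylamino)methyl]-3,6,8-trihydroxy-4,4-dimethylnaphthalen-1(4H)-one F9. Heating F9 with one equivalent of 15 (1,4-dioxane, 90 °C) releases the enone slowly by loss of the amine and traps it by Michael addition, coming back at 18.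

## Further compounds

F1 | step 4 | methyl 2-(3,5-dimethoxyphenyl)acetate | COC(=O)Cc1cc(OC)cc(OC)c1
F2 | step 4 | methyl 2-(3,5-dimethoxyphenyl)-2-methylpropanoate | COC(=O)C(C)(C)c1cc(OC)cc(OC)c1
F3 | step 4 | 2-(3,5-dimethoxyphenyl)-2-methylpropanoic acid | OC(=O)C(C)(C)c1cc(OC)cc(OC)c1
F4 | step 4 | 2-(3,5-dimethoxyphenyl)-2-methylpropanoyl chloride | ClC(=O)C(C)(C)c1cc(OC)cc(OC)c1
F5 | step 4 | dimethyl 2-[2-(3,5-dimethoxyphenyl)-2-methylpropanoyl]propanedioate | COC(=O)C(C(=O)OC)C(=O)C(C)(C)c1cc(OC)cc(OC)c1
F6 | step 6 | methyl 7-bromo-3,8-dihydroxy-6-methoxy-4,4-dimethyl-1-oxo-1,4-dihydronaphthalene-2-carboxylate | COC(=O)C1=C(O)C(C)(C)c2cc(OC)c(Br)c(O)c2C1=O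
F7 | step 6 | methyl 7-(1-ethoxyethenyl)-3,8-dihydroxy-6-methoxy-4,4-dimethyl-1-oxo-1,4-dihydronaphthalene-2-carboxylate | COC(=O)C1=C(O)C(C)(C)c2cc(OC)c(C(=C)OCC)c(O)c2C1=O
F8 | step 7 | 7-acetyl-3,8-dihydroxy-6-methoxy-4,4-dimethylnaphthalen-1(4H)-one | CC(=O)c1c(OC)cc2c(c1O)C(=O)C=C(O)C2(C)C
F9 | step 8 | 7-acetyl-2-[(dimethylamino)methyl]-3,6,8-trihydroxy-4,4-dimethylnaphthalen-1(4H)-one | CC(=O)c1c(O)cc2c(c1O)C(=O)C(CN(C)C)=C(O)C2(C)C
A1 | alternative 1 | methyl 6-methyl-6-(6-methyl-4-oxo-4H-pyran-2-yl)-3,5-dioxoheptanoate | COC(=O)CC(=O)CC(=O)C(C)(C)c1cc(=O)cc(C)o1
A2 | alternative 1 | 7-acetyl-3,6,8-trihydroxy-4,4-dimethylnaphthalen-1(4H)-one (identical with 15) | CC(=O)c1c(O)cc2c(c1O)C(=O)C=C(O)C2(C)C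
A3 | alternative 2 | 4,4'-methylenebis[3,5-dihydroxy-6,6-dimethyl-2-(3-oxobutanoyl)cyclohexa-2,4-dien-1-one] | CC(=O)CC(=O)C1=C(O)C(CC2=C(O)C(C)(C)C(=O)C(C(=O)CC(C)=O)=C2O)=C(O)C(C)(C)C1=O
A4 | alternative 2 | 2,2'-methylenebis(3,6,8-trihydroxy-4,4-dimethylnaphthalen-1(4H)-one) | Oc1cc(O)c2c(c1)C(C)(C)C(O)=C(CC1=C(O)C(C)(C)c3cc(O)cc(O)c3C1=O)C2=O
A5 | alternative 3 | 3,5-dimethoxy-8,8-dimethylbicyclo[4.2.0]octa-1,3,5-trien-7-one | CC1(C)C(=O)c2c(OC)cc(OC)cc21
A6 | alternative 3 | ethoxyethyne | CCOC#C
A7 | alternative 3 | 3-ethoxy-6,8-dimethoxy-4,4-dimethylnaphthalen-1(4H)-one | CCOC1=CC(=O)c2c(OC)cc(OC)cc2C1(C)C
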